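**Plan**
- The target is cut first at the methylene bridge (the bond from the bridging CH2 to ring A, the isobutyryl-bearing ring). This gives ring A triol 11 and the Mannich base 15 of ring B, the acetyl-bearing ring.
- On ring A the chain ArC–CH2–CH(OH)–C(CH3)=CH2 is read as a vinyl unit: its CH2 carries the ring A carbon, and its carbinol carbon carries the isopropenyl group and an oxygen that can come from boron. The aryl–CH2 and CH–isopropenyl bonds are therefore cut together, leading to aryl bromide 4, vinylB(pin) 5 and isopropenyllithium 7.
- Forward: phloroglucinol is acylated, protected as its tris(methoxymethyl) ether and brominated. The three-component coupling, C–B oxidation and acetal removal then finish ring A; ring B is made in three steps, and an ortho-quinone methide alkylation joins the two rings. Both benzene rings are bought and no ring is formed.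
- The only stereocentre, the (R)-carbinol carbon, is set by the chiral bisphosphine–palladium catalyst in the coupling and carried through a stereoretentive oxidation.

Key step: step 4

Assumption: the sense of induction of the ferrocenyl bisphosphine is taken from related conjunctive couplings. The ligand enantiomer is chosen so that the (R)-boronate 9 results, and its mirror image is used if the first run shows the opposite sense.

**Step 1**
Reactants: 1 phloroglucinol
Product: 2 2-methyl-1-(2,4,6-trihydroxyphenyl)propan-1-one
Conditions: isobutyryl chloride, AlCl3 (4 equiv), PhNO2/CH2Cl2, 0 °C to 65 °C; aq. HCl quench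
Reagents that add atoms: isobutyryl chloride, CC(C)C(=O)Cl
Why: Friedel–Crafts C-acylation of the threefold symmetric, highly activated ring gives one mono-ketone, whose acyl group slows a second acylation.

**Step 2**
Reactants: 2 2-methyl-1-(2,4,6-trihydroxyphenyl)propan-1-one
Product: 3 2-methyl-1-[2,4,6-tris(methoxymethoxy)phenyl]propan-1-one
Conditions: NaH (3.6 equiv), MOMCl (3.6 equiv), DMF, 0 °C to rt
Reagents that add atoms: chloromethyl methyl ether, COCCl
Why: Williamson-type O-alkylation of the sodium phenoxides with the hard chloromethyl ether caps all three phenols, including the two hydrogen-bonded to the ketone, so that no acidic proton meets the borate or the catalyst later.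

**Step 3**
Reactants: 3 2-methyl-1-[2,4,6-tris(methoxymethoxy)phenyl]propan-1-one
Product: 4 1-[3-bromo-2,4,6-tris(methoxymethoxy)phenyl]-2-methylpropan-1-one
Conditions: NBS (1.0 equiv), NaHCO3, MeCN, 0 °C
Reagents that add atoms: N-bromosuccinimide, O=C1CCC(=O)N1Br
Why: Electrophilic aromatic bromination at one of two equivalent free positions; one equivalent of NBS at low temperature should stop at the mono-bromide, and no strong acid is released that could cleave the acetals.

**Step 4**
Reactants: 4 1-[3-bromo-2,4,6-tris(methoxymethoxy)phenyl]-2-methylpropan-1-one; 5 vinylboronic acid pinacol ester; 6 2-bromopropene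
Product: 9 2-methyl-1-[3-[(2R)-3-methyl-2-(4,4,5,5-tetramethyl-1,3,2-dioxaborolan-2-yl)but-3-en-1-yl]-2,4,6-tris(methoxymethoxy)phenyl]propan-1-one, via isopropenyllithium 7 (not isolated), via lithium isopropenyl(vinyl)borate 8 (not isolated)
Conditions: 6, t-BuLi (2 equiv per 6), Et2O, −78 °C; then 5 (slight excess over 7), −78 °C to rt, solvent exchanged for THF; then 4, Pd(OAc)2 (5 mol %), one enantiomer of 1,1'-bis[bis(4-methoxy-3,5-dimethylphenyl)phosphino]-2,2'-bis[(dimethylamino)(phenyl)methyl]ferrocene (MandyPhos-type ligand, 6 mol %), NaOTf (3 equiv), degassed THF, 60 °C; rapid filtration through silica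
Reagents that add atoms: none
Why: Aryl bromide 4 adds oxidatively to zerovalent palladium, and NaOTf removes bromide to leave a cationic divalent arylpalladium species that binds the unsubstituted vinyl group of borate 8; this triggers a 1,2-metallate shift in which isopropenyl moves from boron to the boron-bearing carbon anti to palladium, and reductive elimination from the resulting alkylpalladium forms the aryl–CH2 bond. The closest known reaction type is the enantioselective conjunctive cross-coupling of bis(alkenyl)borates with aryl electrophiles, which gives α-substituted allylic boronates. No ring closes; two skeletal bonds form, aryl–CH2 and CH–isopropenyl. The boron-bearing stereocentre is set under catalyst control, the chiral bisphosphine deciding which face of the palladium-bound vinyl group receives the migrating group. The step needs migration of isopropenyl and not of vinyl, and no direct alkenyl transfer to palladium; this is secured because the less hindered vinyl group is the one that coordinates the metal, and the four-coordinate borate, kept free of excess organolithium, does not add to the hindered ketone. The two ortho methoxymethoxy groups slow oxidative addition, which is why the catalyst loading is raised and the mixture is warmed.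

**Step 5**
Reactants: 9 the (R)-allylic boronate
Product: 10 1-[3-[(2R)-2-hydroxy-3-methylbut-3-en-1-yl]-2,4,6-tris(methoxymethoxy)phenyl]-2-methylpropan-1-one
Conditions: 30% H2O2, 3 M NaOH, THF, 0 °C
Reagents that add atoms: hydrogen peroxide, OO
Why: Alkaline peroxide oxidation of the C–B bond moves carbon from boron to oxygen with retention, so the (R)-boronate should give the (R)-alcohol, while the hindered ketone and the acetals are inert to cold alkaline peroxide.

**Step 6**
Reactants: 10 the tris(methoxymethyl) ether of the (R)-allylic alcohol
Product: 11 1-[2,4,6-trihydroxy-3-[(2R)-2-hydroxy-3-methylbut-3-en-1-yl]phenyl]-2-methylpropan-1-one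
Conditions: 3 M aq. HCl (catalytic), MeOH, 0 °C to rt
Reagents that add atoms: none
Why: Acid-catalysed acetal exchange with methanol frees the three phenols under dilute, cold conditions of the kind that spare prenyl-type side chains on phloroglucinols, and the stereocentre takes no part.

**Step 7**
Reactants: 12 2',4',6'-trihydroxyacetophenone
Product: 13 1-(2,4,6-trihydroxy-3-methylphenyl)ethanone
Conditions: NaOMe (3 equiv), MeI (1.1 equiv), MeOH, reflux
Reagents that add atoms: iodomethane, CI
Why: Nuclear methylation of the ambident phloroglucinolate in a protic solvent, where hydrogen bonding to oxygen steers the soft electrophile to carbon; the two free ring positions are equivalent.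

**Step 8**
Reactants: 13 1-(2,4,6-trihydroxy-3-methylphenyl)ethanone
Product: 14 1-(2,6-dihydroxy-4-methoxy-3-methylphenyl)ethanone
Conditions: Me2SO4 (1.0 equiv), K2CO3, acetone, rt to 40 °C
Reagents that add atoms: dimethyl sulfate, COS(=O)(=O)OC
Why: The 4-hydroxyl is the only phenol not flanking the acetyl group and the most acidic, so one equivalent of dimethyl sulfate with a weak base should methylate it selectively (Williamson ether synthesis).

**Step 9**
Reactants: 14 1-(2,6-dihydroxy-4-methoxy-3-methylphenyl)ethanone
Product: 15 1-[3-[(dimethylamino)methyl]-2,6-dihydroxy-4-methoxy-5-methylphenyl]ethanone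
Conditions: 37% aq. HCHO, 40% aq. Me2NH, EtOH, rt
Reagents that add atoms: formaldehyde, C=O; dimethylamine, CNC
Why: Phenolic Mannich reaction at the single unsubstituted ring carbon, which lies ortho and para to free hydroxyl groups.

**Step 10**
Reactants: 11 the ring A triol; 15 the ring B Mannich base
Product: 17 1-[3-[(3-acetyl-2,4-dihydroxy-6-methoxy-5-methylphenyl)methyl]-2,4,6-trihydroxy-5-[(2R)-2-hydroxy-3-methylbut-3-en-1-yl]phenyl]-2-methylpropan-1-one (CNP0162925.1), via ortho-quinone methide 16 (not isolated)
Conditions: 15 (1.1 equiv), 1,4-dioxane, 90 °C, argon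
Reagents that add atoms: none
Why: Thermal loss of dimethylamine from the ortho-hydroxybenzylamine gives ortho-quinone methide 16, which is trapped by Friedel–Crafts-type conjugate C-alkylation at the only free ring carbon of acylphloroglucinol 11, leaving the remote carbinol stereocentre untouched.

**Compound list**
1 | phloroglucinol | Oc1cc(O)cc(O)c1 | starting material
2 | 2-methyl-1-(2,4,6-trihydroxyphenyl)propan-1-one | CC(C)C(=O)c1c(O)cc(O)cc1O | intermediate
3 | 2-methyl-1-[2,4,6-tris(methoxymethoxy)phenyl]propan-1-one | CC(C)C(=O)c1c(OCOC)cc(OCOC)cc1OCOC | intermediate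
4 | 1-[3-bromo-2,4,6-tris(methoxymethoxy)phenyl]-2-methylpropan-1-one | CC(C)C(=O)c1c(OCOC)cc(OCOC)c(Br)c1OCOC | intermediate
5 | vinylboronic acid pinacol ester | C=CB1OC(C)(C)C(C)(C)O1 | starting material
6 | 2-bromopropene | C=C(C)Br | starting material
7 | isopropenyllithium | [Li]C(C)=C | intermediate (not isolated)
8 | lithium isopropenyl(vinyl)borate of pinacol | [Li+].C=C[B-]1(C(C)=C)OC(C)(C)C(C)(C)O1 | intermediate (not isolated)
9 | 2-methyl-1-[3-[(2R)-3-methyl-2-(4,4,5,5-tetramethyl-1,3,2-dioxaborolan-2-yl)but-3-en-1-yl]-2,4,6-tris(methoxymethoxy)phenyl]propan-1-one | C=C(C)[C@H](B1OC(C)(C)C(C)(C)O1)Cc1c(OCOC)cc(OCOC)c(C(=O)C(C)C)c1OCOC | intermediate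
10 | 1-[3-[(2R)-2-hydroxy-3-methylbut-3-en-1-yl]-2,4,6-tris(methoxymethoxy)phenyl]-2-methylpropan-1-one | C=C(C)[C@H](O)Cc1c(OCOC)cc(OCOC)c(C(=O)C(C)C)c1OCOC | intermediate
11 | 1-[2,4,6-trihydroxy-3-[(2R)-2-hydroxy-3-methylbut-3-en-1-yl]phenyl]-2-methylpropan-1-one | C=C(C)[C@H](O)Cc1c(O)cc(O)c(C(=O)C(C)C)c1O | intermediate
12 | 2',4',6'-trihydroxyacetophenone | CC(=O)c1c(O)cc(O)cc1O | starting material
13 | 1-(2,4,6-trihydroxy-3-methylphenyl)ethanone | CC(=O)c1c(O)cc(O)c(C)c1O | intermediate
14 | 1-(2,6-dihydroxy-4-methoxy-3-methylphenyl)ethanone | CC(=O)c1c(O)cc(OC)c(C)c1O | intermediate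
15 | 1-[3-[(dimethylamino)methyl]-2,6-dihydroxy-4-methoxy-5-methylphenyl]ethanone | CC(=O)c1c(O)c(CN(C)C)c(OC)c(C)c1O | intermediate
16 | 2-acetyl-3-hydroxy-5-methoxy-4-methyl-6-methylidenecyclohexa-2,4-dien-1-one (ortho-quinone methide of ring B) | CC(=O)C1=C(O)C(C)=C(OC)C(=C)C1=O | intermediate (not isolated)
17 | 1-[3-[(3-acetyl-2,4-dihydroxy-6-methoxy-5-methylphenyl)methyl]-2,4,6-trihydroxy-5-[(2R)-2-hydroxy-3-methylbut-3-en-1-yl]phenyl]-2-methylpropan-1-one | C=C(C)[C@H](O)Cc1c(O)c(Cc2c(O)c(C(C)=O)c(O)c(C)c2OC)c(O)c(C(=O)C(C)C)c1O | target

**Count**
Total steps: 10. Longest linear sequence: 7 (steps 1 to 6, then step 10); the ring B branch (steps 7 to 9) joins at step 10.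

**Steps most likely to fail**

Step 4. Oxidative addition into the doubly ortho-oxygenated bromide may be slow. Direct transfer of an alkenyl group from boron to palladium (Suzuki-type) may then compete, and the bulky aryl group may erode the facial discrimination. The fallback leaves the coupling and makes the side chain from a prenyl group by known reactions, setting out from 2 and returning at 10. C-Prenylation of 2 with prenyl bromide in cold aqueous KOH would give 2-methyl-1-[2,4,6-trihydroxy-3-(3-methylbut-2-en-1-yl)phenyl]propan-1-one F1. NaH and chloromethyl methyl ether in DMF would give 2-methyl-1-[3-(3-methylbut-2-en-1-yl)-2,4,6-tris(methoxymethoxy)phenyl]propan-1-one F2. Shi epoxidation (KHSO5 as Oxone, the D-fructose-derived ketone 1,2:4,5-di-O-isopropylidene-β-D-erythro-2,3-hexodiulo-2,6-pyranose, pH about 10.5, MeCN/dimethoxymethane/water, 0 °C) should give 1-[3-[[(2R)-3,3-dimethyloxiran-2-yl]methyl]-2,4,6-tris(methoxymethoxy)phenyl]-2-methylpropan-1-one F3; the ketone of the L series is used if the opposite face is attacked. Diethylaluminium 2,2,6,6-tetramethylpiperidide, Et2Al(TMP), in toluene at 0 °C should then remove a methyl proton and open the epoxide at its tertiary carbon. The secondary C–O bond stays intact, so the configuration is kept and alcohol 10 results.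

Step 10. The quinone methide may be captured at oxygen, or the methylene-bridged product may fragment and recombine on heating, exchanging its two halves into symmetric dimers; loss of the amine may also be sluggish. The fallback reverses the roles of the two rings, setting out from 11 and returning at 17. Aqueous formaldehyde and dimethylamine in ethanol should aminomethylate the one free ring carbon of 11 to give 1-[3-[(dimethylamino)methyl]-2,4,6-trihydroxy-5-[(2R)-2-hydroxy-3-methylbut-3-en-1-yl]phenyl]-2-methylpropan-1-one F4. Warming F4 with the ring B ketone 14 in dioxane would let the more readily formed ring A quinone methide be trapped at the free ring carbon of 14, giving 17.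

Step 6. During acetal cleavage a freed ortho phenol may add to the protonated isopropenyl group (closure to a chroman), the allylic alcohol may ionise, or the acetal para to the ketone may cleave incompletely. The fallback avoids Brønsted acid by exchanging the protecting groups, setting out from 10 and returning at 11. Et3SiOTf and 2,2'-bipyridyl in CH2Cl2 at 0 °C convert aryl methoxymethyl ethers directly into aryl triethylsilyl ethers and silylate the alcohol. This would give 2-methyl-1-[3-[(2R)-3-methyl-2-(triethylsilyloxy)but-3-en-1-yl]-2,4,6-tris(triethylsilyloxy)phenyl]propan-1-one F5. Bu4NF buffered with acetic acid in THF at 0 °C would then remove all four silyl groups to give 11.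

**Further compounds**
F1 | step 4 | 2-methyl-1-[2,4,6-trihydroxy-3-(3-methylbut-2-en-1-yl)phenyl]propan-1-one | CC(C)C(=O)c1c(O)cc(O)c(CC=C(C)C)c1O
F2 | step 4 | 2-methyl-1-[3-(3-methylbut-2-en-1-yl)-2,4,6-tris(methoxymethoxy)phenyl]propan-1-one | CC(C)C(=O)c1c(OCOC)cc(OCOC)c(CC=C(C)C)c1OCOC
F3 | step 4 | 1-[3-[[(2R)-3,3-dimethyloxiran-2-yl]methyl]-2,4,6-tris(methoxymethoxy)phenyl]-2-methylpropan-1-one | CC(C)C(=O)c1c(OCOC)cc(OCOC)c(C[C@H]2OC2(C)C)c1OCOC
F4 | step 10 | 1-[3-[(dimethylamino)methyl]-2,4,6-trihydroxy-5-[(2R)-2-hydroxy-3-methylbut-3-en-1-yl]phenyl]-2-methylpropan-1-one | C=C(C)[C@H](O)Cc1c(O)c(CN(C)C)c(O)c(C(=O)C(C)C)c1O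
F5 | step 6 | 2-methyl-1-[3-[(2R)-3-methyl-2-(triethylsilyloxy)but-3-en-1-yl]-2,4,6-tris(triethylsilyloxy)phenyl]propan-1-one | C=C(C)[C@H](O[Si](CC)(CC)CC)Cc1c(O[Si](CC)(CC)CC)cc(O[Si](CC)(CC)CC)c(C(=O)C(C)C)c1O[Si](CC)(CC)CC
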